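## Retrosynthetic overview

1. Target ⇐ double olefin cross-metathesis (allyl → prenyl at C2′ and C5′) of the 2′,5′-diallyl-6-(1,1-dimethylallyl) triol.
2. That triol ⇐ one-pot triple aromatic Claisen rearrangement of the (2S)-flavan carrying a 7-O-prenyl ether and 3′,4′-di-O-allyl ethers (O-prenyl → C6 reverse prenyl; O-allyl → C-allyl).
3. Flavan tri-ether ⇐ metal-free asymmetric reductive cyclisation of a 2-hydroxychalcone (chiral phosphoric acid + Hantzsch ester); this new step forms the O1–C2 bond and sets C2.
4. Chalcone ⇐ Claisen–Schmidt condensation of 3′,4′-bis(allyloxy)acetophenone with 2-hydroxy-4-(prenyloxy)benzaldehyde, each made by one O-alkylation of an achiral commercial phenol.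
5. Ring order: rings A and B are bought; the pyran ring C is the only ring formed (step 4).

Assumptions: flavan numbering is used (O1, C2–C8a; B ring primed); allyl = prop-2-en-1-yl, prenyl = 3-methylbut-2-en-1-yl. The target SMILES corresponds to the 2S configuration. The (R)-catalyst is written for the new step; if its sense of induction proves opposite, the (S)-catalyst is used with no other change.

## Route

Step 1
Reactants: 1 1-(3,4-dihydroxyphenyl)ethan-1-one
Product: 2 bis(allyl) ether 1-[3,4-bis(prop-2-en-1-yloxy)phenyl]ethan-1-one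
Conditions: allyl bromide (2.5 equiv), K2CO3 (3 equiv), DMF, 60 °C
Reagents that add atoms: allyl bromide, C=CCBr
Why: Williamson etherification (SN2) of both phenoxides with the allylic bromide; the ketone is inert to K2CO3 and no stereocentre is involved.

Step 2
Reactants: 3 2,4-dihydroxybenzaldehyde
Product: 4 prenyl ether 2-hydroxy-4-[(3-methylbut-2-en-1-yl)oxy]benzaldehyde
Conditions: prenyl bromide (1.05 equiv), K2CO3 (1.1 equiv), acetone, rt
Reagents that add atoms: prenyl bromide (1-bromo-3-methylbut-2-ene), CC(C)=CCBr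
Why: Regioselective Williamson etherification: the 2-OH is locked in a hydrogen bond to the aldehyde and is the poorer nucleophile, so one equivalent of prenyl bromide alkylates the 4-OH.

Step 3
Reactants: 2 1-[3,4-bis(prop-2-en-1-yloxy)phenyl]ethan-1-one; 4 2-hydroxy-4-[(3-methylbut-2-en-1-yl)oxy]benzaldehyde
Product: 5 chalcone (2E)-1-[3,4-bis(allyloxy)phenyl]-3-[2-hydroxy-4-(prenyloxy)phenyl]prop-2-en-1-one
Conditions: KOH (3 equiv), EtOH/H2O, rt to 40 °C; AcOH quench to pH 6
Reagents that add atoms: none
Why: Claisen–Schmidt (crossed aldol) condensation of the methyl ketone enolate with the non-enolisable aldehyde, then E1cB dehydration to the favoured E-enone; allyl and prenyl aryl ethers are stable to hydroxide.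

Step 4
Reactants: 5 (2E)-1-[3,4-bis(allyloxy)phenyl]-3-[2-hydroxy-4-(prenyloxy)phenyl]prop-2-en-1-one
Product: 9 (2S)-2-[3,4-bis(allyloxy)phenyl]-7-(prenyloxy)chromane, via flavylium phosphate 6 (not isolated), via 4H-flavene 7 (not isolated), via dihydrochromenylium phosphate 8 (not isolated)
Conditions: (R)-TRIP (10 mol %), Hantzsch ester (2.5 equiv), CHCl3 (0.05 M), 5 Å MS, 45 °C, dark
Reagents that add atoms: none
Why: Proposed new method: the phosphoric acid protonates the chalcone carbonyl, the 4-alkoxy-stabilised hydroxyallyl cation rotates about the former C=C bond and is closed by the 2-OH with loss of water to flavylium phosphate 6, Hantzsch ester delivers hydride to C4 to give the achiral enol ether 7, the acid protonates C3 to give the oxocarbenium/chiral phosphate contact ion pair 8, and a second Hantzsch ester, hydrogen-bonded through N–H to the phosphate, transfers hydride to one face of C2 to set the 2S centre (any dihydrochalcone from direct conjugate reduction enters the same ion pair through its cyclic hemiketal); the closest known reaction types are the phosphoric acid/Hantzsch ester cascade transfer hydrogenation of quinolines (1,4-hydride addition, protonation, 1,2-hydride addition) and chiral-phosphate-controlled hydride reduction of isobenzopyrylium-type oxocarbenium ions, whereas this cascade from a 2-hydroxychalcone to an enantioenriched flavan has, to my knowledge, not been shown.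

Step 5
Reactants: 9 (2S)-2-[3,4-bis(allyloxy)phenyl]-7-(prenyloxy)chromane
Product: 10 3,6-diallyl-4-[(2S)-7-hydroxy-6-(2-methylbut-3-en-2-yl)chroman-2-yl]benzene-1,2-diol
Conditions: PhNEt2 (0.05 M), 195 °C (microwave, sealed, Ar), 1–2 h
Reagents that add atoms: none
Why: Three aromatic Claisen [3,3] rearrangements, each followed by tautomerisation: each catechol allyl ether has only one free ortho carbon (C2′ for O3′, C5′ for O4′), and the prenyl ether delivers its tertiary terminus to C6 (para to the ring oxygen and unhindered, whereas C8 lies between two oxygens) to give the 1,1-dimethylallyl group; the neutral amine medium does not touch the C2 centre.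

Step 6
Reactants: 10 3,6-diallyl-4-[(2S)-7-hydroxy-6-(2-methylbut-3-en-2-yl)chroman-2-yl]benzene-1,2-diol
Product: 11 (2S)-2-[3,4-dihydroxy-2,5-bis(3-methylbut-2-en-1-yl)phenyl]-6-(2-methylbut-3-en-2-yl)chroman-7-ol
Conditions: Grubbs II (2 × 5 mol %), 2-methyl-2-butene/CH2Cl2 1:1, 40 °C (sealed)
Reagents that add atoms: 2-methylbut-2-ene, CC=C(C)C
Why: Olefin cross-metathesis: the two unhindered allyl-arene termini exchange =CH2 for =CMe2 with the excess trisubstituted olefin, the vinyl group on the quaternary carbon of the 1,1-dimethylallyl unit is too hindered to enter the catalytic cycle, and free phenols are tolerated by the ruthenium carbene; C2 is not involved.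

## Compound list

1 | 1-(3,4-dihydroxyphenyl)ethan-1-one (3′,4′-dihydroxyacetophenone) | CC(=O)c1ccc(O)c(O)c1 | starting material
2 | 1-[3,4-bis(prop-2-en-1-yloxy)phenyl]ethan-1-one | CC(=O)c1ccc(OCC=C)c(OCC=C)c1 | intermediate
3 | 2,4-dihydroxybenzaldehyde | O=Cc1ccc(O)cc1O | starting material
4 | 2-hydroxy-4-[(3-methylbut-2-en-1-yl)oxy]benzaldehyde | O=Cc1ccc(OCC=C(C)C)cc1O | intermediate
5 | (2E)-1-[3,4-bis(prop-2-en-1-yloxy)phenyl]-3-{2-hydroxy-4-[(3-methylbut-2-en-1-yl)oxy]phenyl}prop-2-en-1-one | O=C(/C=C/c1ccc(OCC=C(C)C)cc1O)c1ccc(OCC=C)c(OCC=C)c1 | intermediate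
6 | 2-[3,4-bis(allyloxy)phenyl]-7-(prenyloxy)chromenylium (flavylium) cation, counter-ion = catalyst phosphate | C=CCOc1ccc(-c2ccc3ccc(OCC=C(C)C)cc3[o+]2)cc1OCC=C | intermediate (not isolated)
7 | 2-[3,4-bis(allyloxy)phenyl]-7-(prenyloxy)-4H-chromene | C=CCOc1ccc(C2=CCc3ccc(OCC=C(C)C)cc3O2)cc1OCC=C | intermediate (not isolated)
8 | 2-[3,4-bis(allyloxy)phenyl]-7-(prenyloxy)-3,4-dihydrochromenylium cation (cyclic oxocarbenium), counter-ion = catalyst phosphate | C=CCOc1ccc(C2=[O+]c3cc(OCC=C(C)C)ccc3CC2)cc1OCC=C | intermediate (not isolated)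
9 | (2S)-2-[3,4-bis(prop-2-en-1-yloxy)phenyl]-7-[(3-methylbut-2-en-1-yl)oxy]-3,4-dihydro-2H-chromene | CC(C)=CCOc1ccc2c(c1)O[C@H](c1ccc(OCC=C)c(OCC=C)c1)CC2 | intermediate
10 | 3,6-diallyl-4-[(2S)-7-hydroxy-6-(2-methylbut-3-en-2-yl)-3,4-dihydro-2H-chromen-2-yl]benzene-1,2-diol | C=CC(C)(C)c1cc2c(cc1O)O[C@H](c1cc(CC=C)c(O)c(O)c1CC=C)CC2 | intermediate
11 | (2S)-2-[3,4-dihydroxy-2,5-bis(3-methylbut-2-en-1-yl)phenyl]-6-(2-methylbut-3-en-2-yl)-3,4-dihydro-2H-chromen-7-ol | C=CC(C)(C)c1cc2c(cc1O)O[C@H](c1cc(CC=C(C)C)c(O)c(O)c1CC=C(C)C)CC2 | target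

## Step count and risks

Total steps: 6 (steps 1 and 2 are parallel one-step branches, followed by four linear steps).
Longest linear sequence: 5 steps (1 → 2 → 5 → 9 → 10 → 11, or equally 3 → 4 → 5 → 9 → 10 → 11).

**Step 4 (the proposed new reductive cyclisation).** Three things can go wrong:
- flavylium formation from the E-chalcone may be slow under a weak acid;
- the oxocarbenium ion pair 8 has no hydrogen-bond handle, so the ee may be moderate;
- some hydride may add at C2 of 6, or 7 may dimerise with 8.

The ee is checked on 9 by chiral HPLC. The fallback uses known chemistry, sets out from 5 and comes back at 9. The enone C=C of 5 is reduced chemoselectively with catalytic copper hydride (Stryker's reagent 5 mol %, PMHS, t-BuOH, toluene, rt) to the dihydrochalcone 1-[3,4-bis(allyloxy)phenyl]-3-[2-hydroxy-4-(prenyloxy)phenyl]propan-1-one F1. Corey–Bakshi–Shibata reduction of the aryl ketone ((S)-Me-CBS 20 mol %, catecholborane 2.2 equiv, toluene, −78 °C) gives the carbinol (1R)-1-[3,4-bis(allyloxy)phenyl]-3-[2-hydroxy-4-(prenyloxy)phenyl]propan-1-ol F2. Mitsunobu etherification (PPh3, DIAD, THF, 0 °C) then closes the pyran ring with inversion at the benzylic carbon and gives (2S)-9.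

**Step 5 (triple Claisen).** The hazards are:
- some migration of the prenyl group to C8 (the isomer is removed by chromatography);
- a para shift of the O3′ allyl group to C6′;
- abnormal Claisen rearrangement or cyclisation of the free o-(1,1-dimethylallyl)phenol at 195 °C.

The fallback sets out from 9 and comes back at 10. It switches from a free-phenol to an acylative rearrangement: 9 is heated with Ac2O (6 equiv) and NaOAc in PhNEt2 at 190 °C, so each phenol is acetylated as soon as it is unveiled. The product is the triacetate (2S)-2-(3,4-diacetoxy-2,5-diallylphenyl)-6-(2-methylbut-3-en-2-yl)chroman-7-yl acetate F3, which has no ArOH to start the ene or cyclisation pathways and is purified at this stage. Methanolysis (K2CO3, MeOH, rt) then gives 10. This fallback does not change the C6/C8 ratio.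

**Step 6 (double cross-metathesis).** The free, hindered catechol may chelate and deactivate ruthenium, and Ru–H species may isomerise allyl to propenyl. The fallback sets out from 10 and comes back at 11. The catechol alone is masked by condensation with phenylboronic acid (1.05 equiv, toluene, 4 Å MS) as the cyclic boronate 4,7-diallyl-5-[(2S)-7-hydroxy-6-(2-methylbut-3-en-2-yl)chroman-2-yl]-2-phenyl-1,3,2-benzodioxaborole F4. Cross-metathesis under the step 6 conditions gives the diprenyl boronate 4,7-bis(3-methylbut-2-en-1-yl)-5-[(2S)-7-hydroxy-6-(2-methylbut-3-en-2-yl)chroman-2-yl]-2-phenyl-1,3,2-benzodioxaborole F5. Mild hydrolysis (aq. NaHCO3/MeOH, rt) releases 11.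

## Further compounds

F1 | step 4 | 1-[3,4-bis(prop-2-en-1-yloxy)phenyl]-3-{2-hydroxy-4-[(3-methylbut-2-en-1-yl)oxy]phenyl}propan-1-one | O=C(CCc1ccc(OCC=C(C)C)cc1O)c1ccc(OCC=C)c(OCC=C)c1
F2 | step 4 | (1R)-1-[3,4-bis(prop-2-en-1-yloxy)phenyl]-3-{2-hydroxy-4-[(3-methylbut-2-en-1-yl)oxy]phenyl}propan-1-ol | O[C@H](CCc1ccc(OCC=C(C)C)cc1O)c1ccc(OCC=C)c(OCC=C)c1
F3 | step 5 | (2S)-2-(3,4-diacetoxy-2,5-diallylphenyl)-6-(2-methylbut-3-en-2-yl)chroman-7-yl acetate | C=CC(C)(C)c1cc2c(cc1OC(C)=O)O[C@H](c1cc(CC=C)c(OC(C)=O)c(OC(C)=O)c1CC=C)CC2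
F4 | step 6 | 4,7-diallyl-5-[(2S)-7-hydroxy-6-(2-methylbut-3-en-2-yl)chroman-2-yl]-2-phenyl-1,3,2-benzodioxaborole | C=CC(C)(C)c1cc2c(cc1O)O[C@H](c1cc(CC=C)c3OB(c4ccccc4)Oc3c1CC=C)CC2
F5 | step 6 | 4,7-bis(3-methylbut-2-en-1-yl)-5-[(2S)-7-hydroxy-6-(2-methylbut-3-en-2-yl)chroman-2-yl]-2-phenyl-1,3,2-benzodioxaborole | C=CC(C)(C)c1cc2c(cc1O)O[C@H](c1cc(CC=C(C)C)c3OB(c4ccccc4)Oc3c1CC=C(C)C)CC2
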